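The route rests on cutting the C–C single bond at the centre of the acyclic (E,E)-diene, between the CH= of the disubstituted alkene and the methyl-bearing sp2 carbon. The feature exploited is that this CH=CH–CH2 unit is the retron of an allyl group: its terminal =CH2 carries the only unhindered vinylic C–H bonds of the butenolide half. An oxidative Heck vinylation joins the complete (5E)-alkylidenebutenolide, carrying the S stereocentre and a plain allyl terminus, to a trisubstituted alkenyl pinacol boronate that carries the furan–CH2–furan unit. One operation makes the bond, sets the E-CH=CH geometry and finishes the target. Only one partner is preactivated.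

Key step: step 11

Remark on the chemistry: the exocyclic alkene of the target has its side chain cis to ring C-4 and trans to the ring oxygen (5E), the less stable geometry, so it is made by a stereospecific elimination; aldol adduct 10 is drawn as the Felkin member of the erythro pair, whose other member gives the same alkene.

Step 1
Reactants: 1 3-methylfuran-2(5H)-one
Product: 2 3-methyl-2-(trimethylsilyloxy)furan
Conditions: Me3SiOTf, Et3N, CH2Cl2, 0 °C; distillation
Reagents that add atoms: trimethylsilyl triflate, C[Si](C)(C)OS(=O)(=O)C(F)(F)F
Why: Soft enolisation and O-silylation of the butenolide should give the aromatic 2-silyloxyfuran, a vinylogous silyl ketene acetal that is nucleophilic at C-5.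

Step 2
Reactants: 3 (R)-4-benzyl-3-propionyloxazolidin-2-one; 4 allyl iodide
Product: 6 (R)-4-benzyl-3-[(S)-2-methylpent-4-enoyl]oxazolidin-2-one, via sodium Z-enolate 5 (not isolated)
Conditions: NaN(SiMe3)2, THF, −78 °C; then 4, −78 to −45 °C
Reagents that add atoms: none
Why: Evans asymmetric alkylation, in which the chelated Z-enolate is attacked by allyl iodide on the face opposite the benzyl group of the (R)-auxiliary, which sets the S configuration of the methyl-bearing stereocentre of the target.

Step 3
Reactants: 6 (R)-4-benzyl-3-[(S)-2-methylpent-4-enoyl]oxazolidin-2-one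
Product: 7 (S)-2-methylpent-4-en-1-ol
Conditions: LiBH4, H2O (1 equiv), Et2O, 0 °C
Reagents that add atoms: none
Why: Reductive cleavage of the imide by borohydride takes place at the exocyclic carbonyl, leaves the terminal alkene alone and does not epimerise the α-centre.

Step 4
Reactants: 7 (S)-2-methylpent-4-en-1-ol
Product: 8 (S)-2-methylpent-4-enal
Conditions: TEMPO (cat.), PhI(OAc)2, CH2Cl2, rt; aqueous NaHCO3 wash, careful concentration, used at once
Reagents that add atoms: none
Why: Oxoammonium (TEMPO) oxidation stops at the aldehyde under non-basic conditions, so the enolisable S centre of this volatile aldehyde should be kept.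

Step 5
Reactants: 8 (S)-2-methylpent-4-enal; 2 3-methyl-2-(trimethylsilyloxy)furan
Product: 10 (5S)-5-[(1R,2S)-1-hydroxy-2-methylpent-4-en-1-yl]-3-methylfuran-2(5H)-one, via trimethylsilyl ether 9 (not isolated)
Conditions: Bu4NF (10 mol %), THF, −78 °C; then 1 M HCl, 0 °C; chromatography
Reagents that add atoms: none
Why: Fluoride-catalysed vinylogous Mukaiyama aldol addition, in which the naked furanolate adds through C-5 in an open, dipole-minimised transition state that should favour the 5,1′-unlike (erythro) relation, Felkin–Anh attack on the (S)-aldehyde sets C-1′ as R, the erythro partner from the other aldehyde face has the same 5,1′ relation and converges in step 6, and only the threo isomers are removed by chromatography.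

Step 6
Reactants: 10 (5S)-5-[(1R,2S)-1-hydroxy-2-methylpent-4-en-1-yl]-3-methylfuran-2(5H)-one
Product: 11 (5E)-3-methyl-5-[(2S)-2-methylpent-4-en-1-ylidene]furan-2(5H)-one
Conditions: PPh3, DEAD, THF, −30 °C to rt, dark
Reagents that add atoms: none
Why: Mitsunobu-type dehydration, in which the oxyphosphonium salt of the carbinol loses the acidic H-5 by stereospecific anti-periplanar E2 elimination, and in the unlike isomer this conformation holds the side chain on the side of ring C-4, which gives the 5E alkene and erases both temporary stereocentres without touching the S centre.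

Step 7
Reactants: 12 3-bromofuran; 13 4-bromofuran-2-carbaldehyde
Product: 15 (4-bromofuran-2-yl)(furan-3-yl)methanol (racemic), via furan-3-yllithium 14 (not isolated)
Conditions: n-BuLi, Et2O, −78 °C; then 13, −78 °C; H2O
Reagents that add atoms: none
Why: Bromine–lithium exchange followed by 1,2-addition, since at −78 °C furan-3-yllithium keeps its position and should add to the aldehyde faster than it exchanges with the ring bromide, and the racemic carbinol centre is removed in step 8.

Step 8
Reactants: 15 (4-bromofuran-2-yl)(furan-3-yl)methanol
Product: 16 4-bromo-2-(furan-3-ylmethyl)furan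
Conditions: Et3SiH, CF3CO2H, CH2Cl2, −20 to 0 °C, short contact
Reagents that add atoms: none
Why: Ionic hydrogenation, in which the acid ionises the doubly furyl-stabilised carbinol and excess silane traps the cation by hydride transfer before it can alkylate a furan ring, the C–Br bond staying intact.

Step 9
Reactants: 16 4-bromo-2-(furan-3-ylmethyl)furan; 17 but-3-en-1-ylzinc bromide (commercial THF solution)
Product: 18 4-(but-3-en-1-yl)-2-(furan-3-ylmethyl)furan
Conditions: Pd(OAc)2 (2 mol %), SPhos (4 mol %), THF, rt to 40 °C
Reagents that add atoms: none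
Why: Negishi sp2–sp3 coupling, in which zerovalent palladium inserts into the C4–Br bond, zinc hands over the primary alkyl group and the bulky biaryl phosphine makes reductive elimination faster than β-hydride elimination, while furans and the terminal alkene are inert.

Step 10
Reactants: 18 4-(but-3-en-1-yl)-2-(furan-3-ylmethyl)furan; 19 isopropenylboronic acid pinacol ester
Product: 20 2-[(2Z)-5-{5-(furan-3-ylmethyl)furan-3-yl}pent-2-en-2-yl]-4,4,5,5-tetramethyl-1,3,2-dioxaborolane (boron trans to the chain, methyl cis to it)
Conditions: RuCl2(H2IMes)(=CH-C6H4-2-Oi-Pr) (second-generation Hoveyda–Grubbs catalyst, 5 mol %), 19 (3 equiv), CH2Cl2, 40 °C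
Reagents that add atoms: none
Why: Olefin cross-metathesis of a terminal alkene with an α-substituted vinyl boronate, driven by loss of ethene, should place the chain trans to the bulky pinacol boronate and cis to methyl (Z by the CIP rules because carbon outranks boron), which is the geometry the diene needs.

Step 11
Reactants: 11 (5E)-3-methyl-5-[(2S)-2-methylpent-4-en-1-ylidene]furan-2(5H)-one; 20 alkenyl pinacol boronate (1.5 equiv)
Product: 21 (5E)-5-[(2S,4E,6E)-9-{5-(furan-3-ylmethyl)furan-3-yl}-2,6-dimethylnona-4,6-dien-1-ylidene]-3-methylfuran-2(5H)-one (target)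
Conditions: Pd(OAc)2·PhS(O)CH2CH2S(O)Ph (10 mol %), 2,6-dimethyl-1,4-benzoquinone, AcOH, dioxane, rt, dark
Reagents that add atoms: none
Why: Transfer of the alkenyl group of 20 from boron to the sulfoxide-ligated Pd(OAc)2 gives an alkenyl complex of divalent palladium with retention of the C=C geometry, and the monosubstituted alkene of 11 then inserts so that the methyl-bearing alkenyl carbon bonds to the terminal CH2 and palladium sits on the internal carbon. Syn β-hydride elimination of the now allylic hydrogen releases the conjugated diene, and the quinone with AcOH returns zerovalent palladium to the divalent state. The closest known reaction type is the oxidative (boron) Heck vinylation of unactivated terminal alkenes with alkenyl pinacol boronates under Pd(OAc)2/bis-sulfoxide catalysis. No ring is closed and no stereocentre is made: the S centre is insulated from the reacting alkene by a CH2 group, and the new CH=CH unit should be E because the syn-elimination conformer keeps the two chain ends apart. Site selectivity for the one monosubstituted alkene over the two trisubstituted alkenes of the butenolide rests on steric access, and selectivity over the furan C–H bonds rests on boron-to-palladium transfer being fast at room temperature in weakly acidic dioxane, whereas furan palladation needs heat and stronger acid. Hydride loss toward the diene and not toward the skipped isomer is favoured by the weaker allylic C–H bond and by sulfoxide ligation, which suppresses re-addition of the palladium hydride, and the hindered quinone avoids a Diels–Alder reaction with the product diene.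

Compound list
1 | 3-methylfuran-2(5H)-one | CC1=CCOC1=O | starting material
2 | 3-methyl-2-(trimethylsilyloxy)furan | Cc1ccoc1O[Si](C)(C)C | intermediate
3 | (R)-4-benzyl-3-propionyloxazolidin-2-one | CCC(=O)N1[C@H](Cc2ccccc2)COC1=O | starting material
4 | allyl iodide | C=CCI | starting material
5 | sodium Z-enolate of 3 | C/C=C(\[O-])N1[C@H](Cc2ccccc2)COC1=O.[Na+] | intermediate
6 | (R)-4-benzyl-3-[(S)-2-methylpent-4-enoyl]oxazolidin-2-one | C=CC[C@H](C)C(=O)N1[C@H](Cc2ccccc2)COC1=O | intermediate
7 | (S)-2-methylpent-4-en-1-ol | C=CC[C@H](C)CO | intermediate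
8 | (S)-2-methylpent-4-enal | C=CC[C@H](C)C=O | intermediate
9 | (5S)-3-methyl-5-[(1R,2S)-2-methyl-1-(trimethylsilyloxy)pent-4-en-1-yl]furan-2(5H)-one | CC1=C[C@@H]([C@H](O[Si](C)(C)C)[C@@H](C)CC=C)OC1=O | intermediate
10 | (5S)-5-[(1R,2S)-1-hydroxy-2-methylpent-4-en-1-yl]-3-methylfuran-2(5H)-one | CC1=C[C@@H]([C@H](O)[C@@H](C)CC=C)OC1=O | intermediate
11 | (5E)-3-methyl-5-[(2S)-2-methylpent-4-en-1-ylidene]furan-2(5H)-one | CC1=C/C(=C\[C@@H](C)CC=C)OC1=O | intermediate
12 | 3-bromofuran | Brc1ccoc1 | starting material
13 | 4-bromofuran-2-carbaldehyde | O=Cc1cc(Br)co1 | starting material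
14 | furan-3-yllithium | [Li]c1ccoc1 | intermediate
15 | (4-bromofuran-2-yl)(furan-3-yl)methanol (racemic) | OC(c1ccoc1)c1cc(Br)co1 | intermediate
16 | 4-bromo-2-(furan-3-ylmethyl)furan | Brc1coc(Cc2ccoc2)c1 | intermediate
17 | but-3-en-1-ylzinc bromide | C=CCC[Zn]Br | starting material
18 | 4-(but-3-en-1-yl)-2-(furan-3-ylmethyl)furan | C=CCCc1coc(Cc2ccoc2)c1 | intermediate
19 | isopropenylboronic acid pinacol ester | CC(=C)B1OC(C)(C)C(C)(C)O1 | starting material
20 | 2-[(2Z)-5-{5-(furan-3-ylmethyl)furan-3-yl}pent-2-en-2-yl]-4,4,5,5-tetramethyl-1,3,2-dioxaborolane | CC1(C)OB(OC1(C)C)/C(C)=C/CCc1coc(Cc2ccoc2)c1 | intermediate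
21 | (5E)-5-[(2S,4E,6E)-9-{5-(furan-3-ylmethyl)furan-3-yl}-2,6-dimethylnona-4,6-dien-1-ylidene]-3-methylfuran-2(5H)-one | CC1=C/C(=C\[C@@H](C)C/C=C/C(C)=C/CCc2coc(Cc3ccoc3)c2)OC1=O | target

Total step count: 11. Longest linear sequence: 6 steps (2, 3, 4, 5, 6, 11). The furan branch takes 5 steps (7, 8, 9, 10, 11).

Steps most likely to fail

Step 11 (oxidative Heck vinylation).
- What may go wrong: boron-to-palladium transfer from the hindered α-methyl alkenyl boronate may be slow. That would leave room for protodeboronation, homocoupling, palladation or oxidation of the furan rings, hydride loss to the wrong side, or drift of the 5E alkene.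
- Fallback: it activates both partners. It sets out from 11 and 20 and comes back at 21.
- Lemieux–Johnson cleavage of the terminal alkene of 11 (OsO4 cat., NaIO4, 2,6-lutidine, dioxane–water) should give (3S)-3-methyl-4-[(2E)-4-methyl-5-oxofuran-2(5H)-ylidene]butanal F1.
- Takai iodo-olefination (CrCl2, CHI3, THF, 0 °C) should turn this into (5E)-5-[(2S,4E)-5-iodo-2-methylpent-4-en-1-ylidene]-3-methylfuran-2(5H)-one F2.
- Suzuki–Miyaura coupling of F2 with 20 (Pd(PPh3)4, TlOEt, THF–water, rt) then forms the same diene bond with retention on both sides and gives 21.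

Step 5 (vinylogous aldol addition).
- What may go wrong: simple diastereoselection for the erythro relation may be poor. The basic furanolate may also epimerise the aldehyde before it adds.
- Fallback: it replaces aldol plus elimination by an olefination. It sets out from 1 and 8 and comes back at 11, by-passing 10 and step 6.
- Radical bromination of 1 (NBS, AIBN, PhCF3, reflux) should give 5-bromo-3-methylfuran-2(5H)-one F3.
- PPh3 in toluene converts this into (4-methyl-5-oxo-2,5-dihydrofuran-2-yl)triphenylphosphonium bromide F4.
- Et3N in CH2Cl2 at 0 °C releases 3-methyl-5-(triphenylphosphoranylidene)furan-2(5H)-one F5.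
- In the presence of 8 this ylide undergoes a Wittig reaction to 11 together with (5Z)-3-methyl-5-[(2S)-2-methylpent-4-en-1-ylidene]furan-2(5H)-one F6.
- The two are separated by chromatography, and F6 can be re-equilibrated by irradiation and recycled.

Step 10 (cross-metathesis).
- What may go wrong: the 1,1-disubstituted boronate may react too slowly, so that homodimerisation or double-bond migration of the terminal alkene wins. Control of the trisubstituted geometry may also be incomplete.
- Fallback: it fixes the geometry by a syn addition to an alkyne. It sets out from 16 and comes back at 20.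
- Pent-3-yn-1-ol is converted (I2, PPh3, imidazole, CH2Cl2) into 5-iodopent-2-yne F7.
- Zinc insertion (Zn, LiCl, THF, 40 °C) gives pent-3-yn-1-ylzinc iodide F8.
- Negishi coupling with 16 (Pd(OAc)2, SPhos, THF) gives 2-(furan-3-ylmethyl)-4-(pent-3-yn-1-yl)furan F9.
- Copper-catalysed protoboration (CuCl, Xantphos, NaOt-Bu, B2pin2, MeOH, THF, rt) adds boron and hydrogen syn, with boron on the less hindered methyl-bearing carbon, to give 20. Any regioisomer is removed by chromatography.

Further compounds
F1 | step 11 | (3S)-3-methyl-4-[(2E)-4-methyl-5-oxofuran-2(5H)-ylidene]butanal | CC1=C/C(=C\[C@@H](C)CC=O)OC1=O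
F2 | step 11 | (5E)-5-[(2S,4E)-5-iodo-2-methylpent-4-en-1-ylidene]-3-methylfuran-2(5H)-one | CC1=C/C(=C\[C@@H](C)C/C=C/I)OC1=O
F3 | step 5 | 5-bromo-3-methylfuran-2(5H)-one (racemic) | CC1=CC(Br)OC1=O
F4 | step 5 | (4-methyl-5-oxo-2,5-dihydrofuran-2-yl)triphenylphosphonium bromide | CC1=CC(OC1=O)[P+](c1ccccc1)(c1ccccc1)c1ccccc1.[Br-]
F5 | step 5 | 3-methyl-5-(triphenylphosphoranylidene)furan-2(5H)-one | CC1=CC(OC1=O)=P(c1ccccc1)(c1ccccc1)c1ccccc1
F6 | step 5 | (5Z)-3-methyl-5-[(2S)-2-methylpent-4-en-1-ylidene]furan-2(5H)-one | CC1=C/C(=C/[C@@H](C)CC=C)OC1=O
F7 | step 10 | 5-iodopent-2-yne | CC#CCCI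
F8 | step 10 | pent-3-yn-1-ylzinc iodide | CC#CCC[Zn]I
F9 | step 10 | 2-(furan-3-ylmethyl)-4-(pent-3-yn-1-yl)furan | CC#CCCc1coc(Cc2ccoc2)c1
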